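**Plan**
- Cuts: the A ring is opened at C4a–C5 (a ring expansion read backwards), leaving a 4-hydroxycyclobutenone on C6 of a γ-pyranone. The C8–C8a bond (carbinol carbon to pyranone C6) is cut next, then the C2–C1' biaryl bond. Isopropyl ethers mask the 7-, 2'- and 4'-hydroxyls.
- Forward: the B-ring boronate is made from 2,4-dihydroxybenzaldehyde. Ring C is bought as pyromeconic acid and is brominated, O-methylated and arylated. C6-lithiation and addition to isopropyl semisquarate follow. Ring A closes last by thermal ring expansion; 8-O-methylation and one BCl3 step finish.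
- Enabling feature: the A ring carries oxygens at C5 and C8 (para), oxygen at C7 and hydrogen at C6, and its C4a–C8a bond is the C5=C6 double bond of a 4-pyranone. This is exactly the hydroquinone pattern released by a 4-alkenyl-4-hydroxy-3-alkoxycyclobutenone with hydrogen at C2.
- Stereochemistry: the target has no stereocentre and no stereogenic double bond. The single carbinol stereocentre made on the way is racemic and is erased in the ring expansion.

Key step: step 11

Assumption: the target is achiral, so the demand for a single enantiomer is met by the compound itself; pyromeconic acid is taken as purchasable.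

**Route**

Step 1
Reactants: 1 2,4-dihydroxybenzaldehyde
Product: 2 2,4-diisopropoxybenzaldehyde
Conditions: i-PrBr (3 equiv), K2CO3, DMF, 70 °C
Reagents that add atoms: 2-bromopropane, CC(C)Br
Why: Williamson ether synthesis; both phenoxides are alkylated in warm DMF with excess secondary bromide (the chelated 2-OH reacts last), and the aldehyde is untouched.

Step 2
Reactants: 2 2,4-diisopropoxybenzaldehyde
Product: 4 2,4-diisopropoxyphenol, via aryl formate 3 (not isolated)
Conditions: mCPBA, CH2Cl2, 0 °C → rt; NaHCO3 wash; then K2CO3 (cat.), MeOH, rt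
Reagents that add atoms: mCPBA, O=C(OO)c1cccc(Cl)c1
Why: Baeyer–Villiger (Dakin-type) oxidation of an electron-rich benzaldehyde proceeds by aryl migration to the formate, which methanolysis cleaves to the phenol while the isopropyl ethers are inert.

Step 3
Reactants: 4 2,4-diisopropoxyphenol
Product: 5 2,4-diisopropoxy-1-methoxybenzene
Conditions: MeI, K2CO3, acetone, reflux
Reagents that add atoms: iodomethane, CI
Why: Williamson O-methylation of a simple phenol, run directly on the air-sensitive phenol.

Step 4
Reactants: 5 2,4-diisopropoxy-1-methoxybenzene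
Product: 6 1-bromo-2,4-diisopropoxy-5-methoxybenzene
Conditions: NBS, MeCN, 0 °C → rt
Reagents that add atoms: N-bromosuccinimide, O=C1CCC(=O)N1Br
Why: Electrophilic aromatic bromination goes to the only unhindered doubly activated carbon, para to the 2-isopropoxy and ortho to the 4-isopropoxy group; the position between the two isopropoxy groups is shielded.

Step 5
Reactants: 6 1-bromo-2,4-diisopropoxy-5-methoxybenzene
Product: 8 2-(2,4-diisopropoxy-5-methoxyphenyl)-4,4,5,5-tetramethyl-1,3,2-dioxaborolane, via aryllithium 7 (not isolated)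
Conditions: n-BuLi, THF, −78 °C; i-PrOBpin, −78 °C → rt; dil. HCl work-up
Reagents that add atoms: 2-isopropoxy-4,4,5,5-tetramethyl-1,3,2-dioxaborolane, CC(C)OB1OC(C)(C)C(C)(C)O1
Why: Bromine–lithium exchange followed by borylation of the aryllithium with an alkoxy-pinacolborane is the standard entry to electron-rich aryl pinacol boronates.

Step 6
Reactants: 9 pyromeconic acid (3-hydroxy-4H-pyran-4-one)
Product: 10 2-bromo-3-hydroxy-4H-pyran-4-one
Conditions: NBS (1.0 equiv), MeCN, 0 °C → rt
Reagents that add atoms: N-bromosuccinimide, O=C1CCC(=O)N1Br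
Why: Electrophilic bromination of the enolic hydroxypyranone occurs at C2, the carbon ortho to the hydroxyl where this ring system takes electrophiles in general (halogenation, Mannich reaction, hydroxymethylation).

Step 7
Reactants: 10 2-bromo-3-hydroxy-4H-pyran-4-one
Product: 11 2-bromo-3-methoxy-4H-pyran-4-one
Conditions: MeI, K2CO3, acetone, rt → 40 °C
Reagents that add atoms: iodomethane, CI
Why: Williamson O-methylation of the acidic enolic hydroxyl under mild carbonate conditions, which the β-bromo enone tolerates.

Step 8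
Reactants: 11 2-bromo-3-methoxy-4H-pyran-4-one; 8 2-(2,4-diisopropoxy-5-methoxyphenyl)-4,4,5,5-tetramethyl-1,3,2-dioxaborolane
Product: 12 2-(2,4-diisopropoxy-5-methoxyphenyl)-3-methoxy-4H-pyran-4-one
Conditions: Pd(OAc)2 (cat.), SPhos (cat.), K3PO4, toluene/H2O, 70 °C
Reagents that add atoms: none
Why: Suzuki–Miyaura coupling; the C2–Br bond is a vinylogous acyl bromide that adds readily to Pd(0), and the biarylphosphine ligand should couple the ortho-alkoxy boronate faster than it protodeboronates.

Step 9
Reactants: 13 diisopropyl squarate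
Product: 15 3-isopropoxycyclobut-3-ene-1,2-dione, via hydroxycyclobutenone 14 (not isolated)
Conditions: LiAlH(Ot-Bu)3, THF, −78 → −20 °C; then aq. HCl, CH2Cl2, rt
Reagents that add atoms: water, O
Why: 1,2-reduction of one squarate carbonyl by the bulky hydride, then acid-promoted ionisation of the allylic carbinol, addition of water at the alkoxy-stabilised terminus and loss of isopropanol, which is the standard squarate-to-cyclobutenedione transposition with hydride as the nucleophile.

Step 10
Reactants: 12 2-(2,4-diisopropoxy-5-methoxyphenyl)-3-methoxy-4H-pyran-4-one; 15 3-isopropoxycyclobut-3-ene-1,2-dione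
Product: 17 4-[6-(2,4-diisopropoxy-5-methoxyphenyl)-5-methoxy-4-oxo-4H-pyran-2-yl]-4-hydroxy-3-isopropoxycyclobut-2-en-1-one (racemic), via 6-lithiopyranone 16 (not isolated)
Conditions: LiTMP (from TMPH, n-BuLi), THF, −78 °C, 15 min; 15 (1.3 equiv), −78 °C; AcOH quench at −78 °C
Reagents that add atoms: none
Why: Deprotonative lithiation by a hindered amide at the ring C–H next to oxygen (the site lithiated in 3-substituted chromones and in uracils) gives a vinyllithium that adds 1,2 to the ketone-like carbonyl of 15, the one flanked by the isopropoxy-bearing carbon, because the other carbonyl is a deactivated vinylogous ester; the carbinol stereocentre forms as a racemate and needs no control.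

Step 11
Reactants: 17 4-[6-(2,4-diisopropoxy-5-methoxyphenyl)-5-methoxy-4-oxo-4H-pyran-2-yl]-4-hydroxy-3-isopropoxycyclobut-2-en-1-one (racemic)
Product: 20 2-(2,4-diisopropoxy-5-methoxyphenyl)-5,8-dihydroxy-7-isopropoxy-3-methoxy-4H-chromen-4-one, via dienylketene 18 (not isolated), via ring-closed dienone 19 (not isolated)
Conditions: degassed p-xylene, 135 °C, Ar
Reagents that add atoms: none
Why: Heating opens the cyclobutenone by conrotatory 4π-electrocyclic cleavage of the bond between the carbonyl and carbinol carbons; the donor hydroxyl rotates outward, so the pyranonyl group turns inward and the (Z)-dienylketene 18 forms with its ketene carbon beside pyranone C5. Disrotatory 6π-electrocyclisation then joins the electrophilic ketene carbon to C5, the nucleophilic β-carbon of the ring enol ether O1–C6=C5, closing the six-membered carbocycle as dienone 19, and enolisation aromatises it to the hydroquinone. This is the Moore rearrangement of 4-aryl- and 4-alkenyl-4-hydroxycyclobutenones, with the pyranone C5=C6 bond in the role usually played by an aryl, furyl or enol-ether double bond. No stereocentre is created, and the racemic carbinol carbon becomes aromatic C8. The substitution pattern of the new ring (C5–OH from the ketene carbon, C6–H, C7–O-i-Pr, C8–OH from the carbinol carbon) is fixed by the constitution of 17, and closure can only occur at C5 because the other neighbour of C6 is the ring oxygen. Exclusion of air should keep the product at the hydroquinone level.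

Step 12
Reactants: 20 2-(2,4-diisopropoxy-5-methoxyphenyl)-5,8-dihydroxy-7-isopropoxy-3-methoxy-4H-chromen-4-one
Product: 21 2-(2,4-diisopropoxy-5-methoxyphenyl)-5-hydroxy-7-isopropoxy-3,8-dimethoxy-4H-chromen-4-one
Conditions: MeI (1.1 equiv), K2CO3, acetone, rt, Ar
Reagents that add atoms: iodomethane, CI
Why: Williamson methylation should select the free 8-hydroxyl, because the 5-hydroxyl is held in a hydrogen bond to the C4 carbonyl and is far less acidic and nucleophilic, the usual behaviour of 5-hydroxyflavones.

Step 13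
Reactants: 21 2-(2,4-diisopropoxy-5-methoxyphenyl)-5-hydroxy-7-isopropoxy-3,8-dimethoxy-4H-chromen-4-one
Product: 22 5,7-dihydroxy-2-(2,4-dihydroxy-5-methoxyphenyl)-3,8-dimethoxy-4H-chromen-4-one (5,7,2',4'-tetrahydroxy-3,8,5'-trimethoxyflavone)
Conditions: BCl3 (excess), CH2Cl2, −78 → 0 °C; then H2O
Reagents that add atoms: none
Why: Lewis-acid dealkylation with boron trichloride cleaves secondary (isopropyl) aryl ethers much faster than methyl ethers, and the boron chelate formed between the 5-oxygen and the C4 carbonyl should keep the carbonyl from activating the 3-methoxy group.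

**Compound list**
1 | 2,4-dihydroxybenzaldehyde | O=Cc1ccc(O)cc1O | starting material
2 | 2,4-diisopropoxybenzaldehyde | O=Cc1ccc(OC(C)C)cc1OC(C)C | intermediate
3 | 2,4-diisopropoxyphenyl formate (formed in situ) | O=COc1ccc(OC(C)C)cc1OC(C)C | intermediate
4 | 2,4-diisopropoxyphenol | Oc1ccc(OC(C)C)cc1OC(C)C | intermediate
5 | 2,4-diisopropoxy-1-methoxybenzene | COc1ccc(OC(C)C)cc1OC(C)C | intermediate
6 | 1-bromo-2,4-diisopropoxy-5-methoxybenzene | COc1cc(Br)c(OC(C)C)cc1OC(C)C | intermediate
7 | (2,4-diisopropoxy-5-methoxyphenyl)lithium (formed in situ) | COc1cc([Li])c(OC(C)C)cc1OC(C)C | intermediate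
8 | 2-(2,4-diisopropoxy-5-methoxyphenyl)-4,4,5,5-tetramethyl-1,3,2-dioxaborolane | COc1cc(B2OC(C)(C)C(C)(C)O2)c(OC(C)C)cc1OC(C)C | intermediate
9 | pyromeconic acid (3-hydroxy-4H-pyran-4-one) | O=c1ccocc1O | starting material
10 | 2-bromo-3-hydroxy-4H-pyran-4-one | O=c1ccoc(Br)c1O | intermediate
11 | 2-bromo-3-methoxy-4H-pyran-4-one | COc1c(Br)occc1=O | intermediate
12 | 2-(2,4-diisopropoxy-5-methoxyphenyl)-3-methoxy-4H-pyran-4-one | COc1cc(-c2occc(=O)c2OC)c(OC(C)C)cc1OC(C)C | intermediate
13 | diisopropyl squarate | CC(C)OC1=C(OC(C)C)C(=O)C1=O | starting material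
14 | 4-hydroxy-2,3-diisopropoxycyclobut-2-en-1-one (racemic, formed in situ) | CC(C)OC1=C(OC(C)C)C(O)C1=O | intermediate
15 | 3-isopropoxycyclobut-3-ene-1,2-dione | CC(C)OC1=CC(=O)C1=O | intermediate
16 | [6-(2,4-diisopropoxy-5-methoxyphenyl)-5-methoxy-4-oxo-4H-pyran-2-yl]lithium (formed in situ) | [Li]c1cc(=O)c(OC)c(-c2cc(OC)c(OC(C)C)cc2OC(C)C)o1 | intermediate
17 | 4-[6-(2,4-diisopropoxy-5-methoxyphenyl)-5-methoxy-4-oxo-4H-pyran-2-yl]-4-hydroxy-3-isopropoxycyclobut-2-en-1-one (racemic) | CC(C)OC1=CC(=O)C1(O)c1cc(=O)c(OC)c(-c2cc(OC)c(OC(C)C)cc2OC(C)C)o1 | intermediate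
18 | (Z)-dienylketene from ring opening of 17 (formed in situ) | O=C=C/C(OC(C)C)=C(/O)c1cc(=O)c(OC)c(-c2cc(OC)c(OC(C)C)cc2OC(C)C)o1 | intermediate
19 | 2-(2,4-diisopropoxy-5-methoxyphenyl)-8-hydroxy-7-isopropoxy-3-methoxy-4aH-chromene-4,5-dione (racemic, formed in situ) | COC1=C(c2cc(OC)c(OC(C)C)cc2OC(C)C)OC2=C(O)C(OC(C)C)=CC(=O)C2C1=O | intermediate
20 | 2-(2,4-diisopropoxy-5-methoxyphenyl)-5,8-dihydroxy-7-isopropoxy-3-methoxy-4H-chromen-4-one | COc1cc(-c2oc3c(O)c(OC(C)C)cc(O)c3c(=O)c2OC)c(OC(C)C)cc1OC(C)C | intermediate
21 | 2-(2,4-diisopropoxy-5-methoxyphenyl)-5-hydroxy-7-isopropoxy-3,8-dimethoxy-4H-chromen-4-one | COc1cc(-c2oc3c(OC)c(OC(C)C)cc(O)c3c(=O)c2OC)c(OC(C)C)cc1OC(C)C | intermediate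
22 | 5,7,2',4'-tetrahydroxy-3,8,5'-trimethoxyflavone | COc1cc(-c2oc3c(OC)c(O)cc(O)c3c(=O)c2OC)c(O)cc1O | target

**Count**
Total steps: 13. Longest linear sequence: 10 steps (steps 1–5, 8, 10, 11, 12, 13).

**Steps most likely to fail**

Step 10. The lithiated pyranone may be lost by self-addition or ring opening before it meets the electrophile, deprotonation may stray to C5, or the semisquarate may be consumed by proton transfer. Fallback, setting out from 12: deprotonation is run with in situ trapping (LiTMP added to 12 and ZnCl2 in THF, −78 °C → rt), so the carbanion is captured at once as [6-(2,4-diisopropoxy-5-methoxyphenyl)-5-methoxy-4-oxo-4H-pyran-2-yl]zinc chloride F1. Iodolysis with I2 should then give 2-(2,4-diisopropoxy-5-methoxyphenyl)-6-iodo-3-methoxy-4H-pyran-4-one F2, a stable compound whose regiochemistry can be secured before going on. Iodine–magnesium exchange with i-PrMgCl·LiCl at −40 °C gives [6-(2,4-diisopropoxy-5-methoxyphenyl)-5-methoxy-4-oxo-4H-pyran-2-yl]magnesium chloride F3, free of amine and amide. Its addition to 15 at −40 °C with an acetic acid quench comes back to the route at 17.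

Step 11. The ketene may be intercepted by the free hydroxyl (inward rotation leading to a butenolide), or the hydroquinone may be oxidised to the 5,8-quinone during reaction and isolation. Fallback, setting out from 17: the tertiary hydroxyl is methylated first (MeI, Ag2O, MeCN, rt) to give 4-[6-(2,4-diisopropoxy-5-methoxyphenyl)-5-methoxy-4-oxo-4H-pyran-2-yl]-3-isopropoxy-4-methoxycyclobut-2-en-1-one F4. Thermolysis in degassed p-xylene should then pass through the (Z)-methoxy-dienylketene F5 and the 8-methoxy-4aH-chromene-4,5-dione F6. Enolisation delivers the 8-methyl ether directly, so the route is rejoined at 21 and step 12 is no longer needed.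

Step 8. The electron-rich ortho-alkoxy boronate may protodeboronate, and aqueous base may displace the activated bromide of 11. Fallback, setting out from 6: bromine–lithium exchange as in step 5 gives 7, which is transmetalated with ZnCl2 (THF, −78 °C → rt) to (2,4-diisopropoxy-5-methoxyphenyl)zinc chloride F7. Negishi coupling of F7 with 11 under anhydrous, base-free conditions (Pd(OAc)2/SPhos, THF, rt → 50 °C) comes back to the route at 12.

**Further compounds**
F1 | step 10 | [6-(2,4-diisopropoxy-5-methoxyphenyl)-5-methoxy-4-oxo-4H-pyran-2-yl]zinc chloride | Cl[Zn]c1cc(=O)c(OC)c(-c2cc(OC)c(OC(C)C)cc2OC(C)C)o1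
F2 | step 10 | 2-(2,4-diisopropoxy-5-methoxyphenyl)-6-iodo-3-methoxy-4H-pyran-4-one | COc1cc(-c2oc(I)cc(=O)c2OC)c(OC(C)C)cc1OC(C)C
F3 | step 10 | [6-(2,4-diisopropoxy-5-methoxyphenyl)-5-methoxy-4-oxo-4H-pyran-2-yl]magnesium chloride | Cl[Mg]c1cc(=O)c(OC)c(-c2cc(OC)c(OC(C)C)cc2OC(C)C)o1
F4 | step 11 | 4-[6-(2,4-diisopropoxy-5-methoxyphenyl)-5-methoxy-4-oxo-4H-pyran-2-yl]-3-isopropoxy-4-methoxycyclobut-2-en-1-one (racemic) | CC(C)OC1=CC(=O)C1(OC)c1cc(=O)c(OC)c(-c2cc(OC)c(OC(C)C)cc2OC(C)C)o1
F5 | step 11 | (Z)-methoxy-dienylketene from ring opening of F4 | O=C=C/C(OC(C)C)=C(/OC)c1cc(=O)c(OC)c(-c2cc(OC)c(OC(C)C)cc2OC(C)C)o1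
F6 | step 11 | 2-(2,4-diisopropoxy-5-methoxyphenyl)-7-isopropoxy-3,8-dimethoxy-4aH-chromene-4,5-dione (racemic) | COC1=C(c2cc(OC)c(OC(C)C)cc2OC(C)C)OC2=C(OC)C(OC(C)C)=CC(=O)C2C1=O
F7 | step 8 | (2,4-diisopropoxy-5-methoxyphenyl)zinc chloride | COc1cc([Zn]Cl)c(OC(C)C)cc1OC(C)C
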